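**Plan**
1. Retrosynthesis: remove the C8 methacrylate and C13 (C11=C13). Then cut the C5–O ether bond (transannular SN2 at C5 by the C10 hydroxyl) and the lactone C12–O6 bond.
2. The resulting 5,6,10-trioxygenated ten-membered ring comes from a bridged C5 ketal acetate. Its C5–O–C10 unit, with C10 fully substituted, is an oxygen atom inserted into the C5–C10 ring-fusion bond of a decalin C5 hydroperoxide (Criegee). The decalin comes from (S)-Wieland–Miescher ketone, methyl bromoacetate and formaldehyde.
3. Forward: ring B is completed first on the C3 thioketal (carbonyl moved from C9 to C8, C7 acetic ester, C8 alcohol). Ring A follows (C4 hydroxymethylation that moves the alkene to C5=C6, C3 acetate), then C5 hydroperoxidation.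
4. The Criegee shift turns the two six-membered rings into the ten-membered carbocycle and the two oxepane rings of the 11-oxabicyclo[4.4.1]undecane. The bridge then serves to oxygenate C6, is opened by reduction at C5, and is closed again with inversion once the γ-lactone is in place.
5. Stereochemistry: C10 from the starting ketone (retained in the shift); C7 by equilibration; C8 and C3 by equatorial hydride attack; C4 by aldol attack anti to the C10 methyl; C6 by outer-face osmylation of the bridged enol ether; C5 by chelation-controlled reduction followed by SN2 inversion.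

Key step: step 15

**Remarks**
- Numbering: C10 (methyl-bearing ether carbon), C1, C2, C3 (OAc), C4 (C15H2OH), C5 (ether CH), C6 (lactone O–CH), C7, C8 (methacrylate), C9; C11 (=C13H2), C12 (lactone C=O). In the decalins β is the face of the C10 methyl.
- Assumption: the target SMILES encodes (5R,10R), a trans (inside–outside) C5–O–C10 bridge. The cis-bridged ketal from the key step is therefore opened and closed again with inversion at C5.
- Reagents are named in the steps; numbers are given to starting materials, intermediates and the target.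
- C15 carries a TBDPS ether so that the C8 TBS ether can be removed first at the end. Compound 20 is drawn as the 5α-hydroperoxide; its C5 configuration is erased in step 15.

**Route**

Step 1
Reactants: 1 (S)-Wieland–Miescher ketone
Product: 2 C3 1,3-dithiolane of 1 (C4=C5 retained; C9 ketone free)
Conditions: HSCH2CH2SH (1.05 equiv), p-TsOH (cat.), AcOH, rt
Reagents that add atoms: ethane-1,2-dithiol, SCCS
Why: Acid-catalysed thioketalisation should be selective for the conjugated C3 carbonyl because the C9 ketone is shielded by the adjacent quaternary C10, and in dithioketals the C4=C5 bond does not migrate.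

Step 2
Reactants: 2 C3 dithiolane
Product: 3 enol triflate (C9–OTf; C8=C9)
Conditions: KN(SiMe3)2, THF, −78 °C; PhNTf2, −78 → 0 °C
Reagents that add atoms: N-phenylbis(trifluoromethanesulfonimide), O=S(=O)(N(c1ccccc1)S(=O)(=O)C(F)(F)F)C(F)(F)F
Why: Enolate O-triflation; C10 bears no hydrogen, so the C9 ketone can enolise only towards C8.

Step 3
Reactants: 3 enol triflate
Product: 4 diene (C4=C5; C8=C9)
Conditions: Pd(OAc)2 (cat.), PPh3, HCO2H, n-Bu3N, DMF, 60 °C
Reagents that add atoms: none
Why: Palladium-catalysed formate reduction of an enol triflate (oxidative addition, formate-to-hydride exchange with loss of CO2, reductive elimination) replaces OTf by H without moving either alkene.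

Step 4
Reactants: 4 diene
Product: 6 8α-alcohol (C3 dithiolane; C4=C5), via B-alkyl-9-BBN adduct 5 (not isolated)
Conditions: 9-borabicyclo[3.3.1]nonane (9-BBN), THF, 65 °C; then NaOH, H2O2, 0 °C
Reagents that add atoms: hydrogen peroxide, OO
Why: Hydroboration–oxidation; the bulky borane should place boron on C8, away from quaternary C10 and anti to the C10 methyl, and leave the hindered trisubstituted C4=C5 bond, while the C8 configuration is removed in step 5.

Step 5
Reactants: 6 8α-alcohol
Product: 7 C8 ketone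
Conditions: SO3·pyridine, DMSO, Et3N, CH2Cl2, 0 °C
Reagents that add atoms: none
Why: Parikh–Doering oxidation converts the secondary alcohol into the ketone without oxidising the thioketal sulfur, which completes the 1,2-transposition of the carbonyl from C9 to C8.

Step 6
Reactants: 7 C8 ketone; 8 methyl bromoacetate
Product: 10 keto ester with 7β-CH2CO2Me, via 7α-epimeric keto ester 9 (not isolated)
Conditions: LiN(SiMe3)2, THF, −78 °C; BrCH2CO2Me, −78 → −20 °C; then NaOCH3 (cat.), MeOH, 0 °C → rt
Reagents that add atoms: methyl bromoacetate, COC(=O)CBr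
Why: Kinetic enolate alkylation should occur at C7 because C9 is neopentyl, and methoxide then equilibrates C7 to the equatorial 7β epimer; the alkene is still at C4=C5, insulated by C6, so equilibration cannot drain into a conjugated enone.

Step 7
Reactants: 10 keto ester
Product: 11 hydroxy ester (8β-OH)
Conditions: LiBH(s-Bu)3, THF, −78 °C; AcOH, −78 °C
Reagents that add atoms: none
Why: Bulky-hydride reduction; axial approach to C8 is blocked by the syn-axial C10 methyl, so hydride should enter equatorially and give the axial 8β-alcohol cis to the C7 side chain, and the cold acidic quench keeps the alkoxide from closing onto the ester.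

Step 8
Reactants: 11 hydroxy ester
Product: 12 TBS ether (8β-OTBS)
Conditions: TBSOTf, 2,6-lutidine, CH2Cl2, −78 → 0 °C
Reagents that add atoms: tert-butyldimethylsilyl trifluoromethanesulfonate, CC(C)(C)[Si](C)(C)OS(=O)(=O)C(F)(F)F
Why: Silyl-triflate silylation is fast enough for the hindered axial alcohol and is carried out at once so that the cis hydroxy ester does not lactonise.

Step 9
Reactants: 12 TBS ether
Product: 13 enone (C3=O; C4=C5)
Conditions: MeI, CaCO3, MeCN–H2O (4:1), 45 °C
Reagents that add atoms: water, O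
Why: S-Methylation of the dithiolane and hydrolysis of the allylic sulfonium ion under buffered neutral conditions should release the enone and leave the silyl ether and the ester.

Step 10
Reactants: 13 enone; 14 formaldehyde
Product: 15 β-hydroxy ketone (4α-CH2OH; C5=C6)
Conditions: KOC(CH3)3, THF, 0 °C; CH2O (monomer in THF), −78 °C; AcOH, −78 °C
Reagents that add atoms: formaldehyde, C=O
Why: Deconjugative aldol reaction of the extended (thermodynamic) dienolate, which under kinetic control attacks formaldehyde through its α-carbon C4 so that the alkene moves to C5=C6; the electrophile enters anti to the axial C10 methyl and sets the 4α centre.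

Step 11
Reactants: 15 β-hydroxy ketone
Product: 16 TBDPS ether
Conditions: TBDPSCl, imidazole, CH2Cl2, 0 °C
Reagents that add atoms: tert-butyl(chloro)diphenylsilane, CC(C)(C)[Si](Cl)(c1ccccc1)c1ccccc1
Why: Silylation of the primary alcohol under nearly neutral conditions closes the retro-aldol and dehydration pathways of the β-hydroxy ketone and gives a non-chelating group that outlasts the C8 TBS ether.

Step 12
Reactants: 16 TBDPS ether
Product: 17 3α-alcohol
Conditions: LiBH(s-Bu)3, THF, −78 °C; AcOH
Reagents that add atoms: none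
Why: Bulky-hydride reduction from the equatorial direction should give the axial 3α-alcohol cis to the equatorial C4 substituent (as for 2-substituted cyclohexanones), and at −78 °C the ketone reacts well before the methyl ester.

Step 13
Reactants: 17 3α-alcohol
Product: 18 3α-acetate
Conditions: Ac2O, pyridine, DMAP (cat.), CH2Cl2, rt
Reagents that add atoms: acetic anhydride, CC(=O)OC(C)=O
Why: DMAP-catalysed acylation installs the C3 acetate of the target on the only free hydroxyl.

Step 14
Reactants: 18 3α-acetate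
Product: 20 C5 hydroperoxide (5α-OOH), via triethylsilyl peroxide 19 (not isolated)
Conditions: Co(acac)2 (cat.), Et3SiH, O2 (1 atm), EtOH, rt; then HCl (cat.), MeOH, 0 °C
Reagents that add atoms: dioxygen, O=O
Why: Mukaiyama hydroperoxidation: hydrogen-atom transfer from a cobalt hydride to C6 gives the tertiary C5 radical (Markovnikov), which is trapped by O2 and silylated, and brief acid methanolysis frees the hydroperoxide; oxygen is expected anti to the C10 methyl.

Step 15
Reactants: 20 C5 hydroperoxide
Product: 22 bridged ketal acetate (5S,10R), via C5 peracetate 21 (not isolated)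
Conditions: Ac2O, pyridine, DMAP (cat.), CH2Cl2, 0 → 40 °C
Reagents that add atoms: acetic anhydride, CC(=O)OC(C)=O
Why: Acetylation gives the peracetate, whose O–O bond ionises in concert with a 1,2-shift of C10 from C5 to the proximal oxygen (Criegee rearrangement, the peroxide counterpart of a Baeyer–Villiger shift, known for 9-decalyl peresters, which give 1,6-epoxycyclodecyl esters); the bridged oxocarbenium ion at C5 is then captured by acetate. No ring is closed by cyclisation: both oxepane rings of the 11-oxabicyclo[4.4.1]undecane and the ten-membered carbocycle arise by ring expansion when the C5–C10 fusion bond becomes C5–O–C10. C10 migrates with retention, so the angular-methyl centre of 1 becomes the C10 ether centre unchanged. The new C5 ketal centre can carry its acetate only on the outer face of the bridgehead, which should give the cis-bridged 5S isomer from either C5 epimer of 20. The step needs migration of C10 rather than C4 or C6; C10 is the only fully substituted neighbour and so the best able to carry positive charge, while C4 is inductively deactivated by the acetoxy and silyloxymethyl groups. The esters and silyl ethers are inert to Ac2O and pyridine.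

Step 16
Reactants: 22 bridged ketal acetate
Product: 23 bridged enol ether (C5=C6)
Conditions: TMSOTf, i-Pr2NEt, CH2Cl2, −78 → 0 °C
Reagents that add atoms: none
Why: Silyl-triflate ionisation of the ketal acetate to the bridged oxocarbenium ion followed by loss of a proton (ketal-to-enol-ether elimination); the hindered amine should take the proton from the C6 methylene and not from the substituted C4 methine, and the bridgehead double bond is permitted because it is trans only within the ten-membered ring.

Step 17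
Reactants: 23 bridged enol ether
Product: 24 6-hydroxy hemiketal (5S,6R)
Conditions: OsO4 (cat.), NMO, acetone–H2O, 0 °C
Reagents that add atoms: osmium tetroxide, O=[Os](=O)(=O)=O; N-methylmorpholine N-oxide, C[N+]1([O-])CCOCC1; water, O
Why: Upjohn dihydroxylation of the electron-rich enol ether gives the α-hydroxy hemiketal; osmylation can occur only on the outer face of the bridgehead alkene, which sets C6 as R.

Step 18
Reactants: 24 6-hydroxy hemiketal
Product: 25 triol (5S,6R,10R)
Conditions: Zn(BH4)2, Et2O, −20 → 0 °C; aq. NH4Cl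
Reagents that add atoms: none
Why: Chelation-controlled reduction (Cram-chelate model) of the α-hydroxy ketone in equilibrium with the hemiketal: zinc bridges the C6 oxygen and the C5 carbonyl and hydride enters anti to C7, which should give the erythro 5S,6R diol and leave the esters untouched.

Step 19
Reactants: 25 triol
Product: 26 hydroxy γ-lactone (5-OH; 10-OH)
Conditions: PPTS (cat.), CH2Cl2, rt
Reagents that add atoms: none
Why: Acid-catalysed lactonisation; the C6 hydroxyl should close the five-membered ring onto C12 in preference to the six-membered alternative from the C5 hydroxyl, which leaves C5–OH as the only secondary alcohol.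

Step 20
Reactants: 26 hydroxy γ-lactone
Product: 28 trans-bridged ether lactone (5R,6R,10R), via C5 triflate 27 (not isolated)
Conditions: Tf2O, 2,6-di-tert-butyl-4-methylpyridine, CH2Cl2, −78 → 0 °C
Reagents that add atoms: none
Why: Cyclodehydrative etherification (Williamson-type displacement of a sulfonate by a hydroxyl): the secondary C5 alcohol is triflated before the tertiary one and the C10 hydroxyl then displaces the triflate across the ring with inversion, converting the 5S alcohol into the 5R ether of the target; both bridgehead configurations are fixed before closure and ionisation at C5 is disfavoured by the adjacent acyloxy group.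

Step 21
Reactants: 28 trans-bridged ether lactone
Product: 31 α-methylene lactone, via Mannich base 29 (not isolated), via trimethylammonium iodide 30 (not isolated)
Conditions: LiN(SiMe3)2, THF, −78 °C; CH2=NMe2+ I−, −78 → 0 °C; then MeI, MeOH, rt; then NaHCO3 (aq.), CH2Cl2
Reagents that add atoms: N,N-dimethylmethyleneiminium iodide, C=[N+](C)C.[I-]
Why: Eschenmoser methylenation (Mannich reaction of the lactone enolate, N-methylation, base-induced loss of trimethylamine); LiN(SiMe3)2 is basic enough for the γ-lactone but not for the acetate.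

Step 22
Reactants: 31 α-methylene lactone
Product: 32 C8 alcohol
Conditions: HF·pyridine, pyridine, THF, 0 °C → rt
Reagents that add atoms: none
Why: Acidic fluoride desilylation should remove the secondary TBS ether before the far more acid-stable primary TBDPS ether.

Step 23
Reactants: 32 C8 alcohol
Product: 33 C8 methacrylate
Conditions: methacrylic anhydride, Et3N, DMAP (cat.), CH2Cl2, 0 °C → rt
Reagents that add atoms: methacrylic anhydride, C=C(C)C(=O)OC(=O)C(C)=C
Why: DMAP-catalysed acylation of the only free hydroxyl.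

Step 24
Reactants: 33 C8 methacrylate
Product: 34 CNP0602302.1
Conditions: HF·pyridine, THF, rt
Reagents that add atoms: none
Why: Fluoride desilylation of the TBDPS ether in acidic medium should free C15–OH without acetyl migration from O3 and without conjugate addition to the two acrylate units.

**Compound list**
1 | (S)-Wieland–Miescher ketone | O=C1CCCC2=CC(=O)CC[C@]12C | starting material
2 | C3 1,3-dithiolane of 1 (C4=C5, C9 ketone) | O=C1CCCC2=CC3(SCCS3)CC[C@]12C | intermediate
3 | C9 enol triflate (C8=C9), C3 dithiolane | O=S(=O)(OC1=CCCC2=CC3(SCCS3)CC[C@]12C)C(F)(F)F | intermediate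
4 | diene (C4=C5, C8=C9), C3 dithiolane | C1=CCCC2=CC3(SCCS3)CC[C@]12C | intermediate
5 | B-(C8-alkyl)-9-BBN adduct of 4 (boron 8α) | C1CCC2CCCC1B2[C@H]3C[C@@]4(C)CCC5(SCCS5)C=C4CC3 | intermediate (not isolated)
6 | 8α-alcohol, C3 dithiolane, C4=C5 | O[C@H]1C[C@@]2(C)CCC3(SCCS3)C=C2CC1 | intermediate
7 | C8 ketone, C3 dithiolane, C4=C5 | O=C1C[C@@]2(C)CCC3(SCCS3)C=C2CC1 | intermediate
8 | methyl bromoacetate | COC(=O)CBr | starting material
9 | 7α-epimer of 10 | O=C1C[C@@]2(C)CCC3(SCCS3)C=C2C[C@H]1CC(=O)OC | intermediate (not isolated)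
10 | keto ester: 7β-CH2CO2Me, C8 ketone, C3 dithiolane | O=C1C[C@@]2(C)CCC3(SCCS3)C=C2C[C@@H]1CC(=O)OC | intermediate
11 | hydroxy ester: 8β-OH, 7β-CH2CO2Me | O[C@@H]1C[C@@]2(C)CCC3(SCCS3)C=C2C[C@@H]1CC(=O)OC | intermediate
12 | 8β-OTBS ether of 11 | CC(C)(C)[Si](C)(C)O[C@@H]1C[C@@]2(C)CCC3(SCCS3)C=C2C[C@@H]1CC(=O)OC | intermediate
13 | enone: C3=O, C4=C5, 7β-CH2CO2Me, 8β-OTBS | CC(C)(C)[Si](C)(C)O[C@@H]1C[C@@]2(C)CCC(=O)C=C2C[C@@H]1CC(=O)OC | intermediate
14 | formaldehyde | C=O | starting material
15 | β-hydroxy ketone: C3=O, 4α-CH2OH, C5=C6 | CC(C)(C)[Si](C)(C)O[C@@H]1C[C@@]2(C)CCC(=O)[C@@H](CO)C2=C[C@@H]1CC(=O)OC | intermediate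
16 | 15-O-TBDPS ether of 15 | CC(C)(C)[Si](C)(C)O[C@@H]1C[C@@]2(C)CCC(=O)[C@@H](CO[Si](c3ccccc3)(c3ccccc3)C(C)(C)C)C2=C[C@@H]1CC(=O)OC | intermediate
17 | 3α-alcohol | CC(C)(C)[Si](C)(C)O[C@@H]1C[C@@]2(C)CC[C@@H](O)[C@@H](CO[Si](c3ccccc3)(c3ccccc3)C(C)(C)C)C2=C[C@@H]1CC(=O)OC | intermediate
18 | 3α-acetate, C5=C6 | CC(C)(C)[Si](C)(C)O[C@@H]1C[C@@]2(C)CC[C@@H](OC(C)=O)[C@@H](CO[Si](c3ccccc3)(c3ccccc3)C(C)(C)C)C2=C[C@@H]1CC(=O)OC | intermediate
19 | C5 triethylsilyl peroxide (5α) | CC(C)(C)[Si](C)(C)O[C@@H]1C[C@@]2(C)CC[C@@H](OC(C)=O)[C@@H](CO[Si](c3ccccc3)(c3ccccc3)C(C)(C)C)[C@]2(OO[Si](CC)(CC)CC)C[C@@H]1CC(=O)OC | intermediate (not isolated)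
20 | trans-decalin C5 hydroperoxide (5α-OOH) | CC(C)(C)[Si](C)(C)O[C@@H]1C[C@@]2(C)CC[C@@H](OC(C)=O)[C@@H](CO[Si](c3ccccc3)(c3ccccc3)C(C)(C)C)[C@]2(OO)C[C@@H]1CC(=O)OC | intermediate
21 | C5 peracetate | CC(C)(C)[Si](C)(C)O[C@@H]1C[C@@]2(C)CC[C@@H](OC(C)=O)[C@@H](CO[Si](c3ccccc3)(c3ccccc3)C(C)(C)C)[C@]2(OOC(C)=O)C[C@@H]1CC(=O)OC | intermediate (not isolated)
22 | bridged C5 ketal acetate (5S,10R), 11-oxabicyclo[4.4.1]undecane | CC(C)(C)[Si](C)(C)O[C@@H]1C[C@@]2(C)CC[C@@H](OC(C)=O)[C@@H](CO[Si](c3ccccc3)(c3ccccc3)C(C)(C)C)[C@](OC(C)=O)(O2)C[C@@H]1CC(=O)OC | intermediate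
23 | bridged enol ether (5Z), C5=C6 | CC(C)(C)[Si](C)(C)O[C@@H]1C[C@@]2(C)CC[C@@H](OC(C)=O)[C@@H](CO[Si](c3ccccc3)(c3ccccc3)C(C)(C)C)/C(O2)=C/[C@@H]1CC(=O)OC | intermediate
24 | bridged 6-hydroxy hemiketal (5S,6R) | CC(C)(C)[Si](C)(C)O[C@@H]1C[C@@]2(C)CC[C@@H](OC(C)=O)[C@@H](CO[Si](c3ccccc3)(c3ccccc3)C(C)(C)C)[C@](O)(O2)[C@H](O)[C@@H]1CC(=O)OC | intermediate
25 | ten-membered triol (5S,6R,10R): 5-OH, 6-OH, 10-OH | CC(C)(C)[Si](C)(C)O[C@@H]1C[C@](C)(O)CC[C@@H](OC(C)=O)[C@@H](CO[Si](c2ccccc2)(c2ccccc2)C(C)(C)C)[C@H](O)[C@H](O)[C@@H]1CC(=O)OC | intermediate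
26 | hydroxy γ-lactone (6,12-olide; 5S-OH; 10-OH) | CC(C)(C)[Si](C)(C)O[C@@H]1C[C@](C)(O)CC[C@@H](OC(C)=O)[C@@H](CO[Si](c2ccccc2)(c2ccccc2)C(C)(C)C)[C@H](O)[C@@H]2OC(=O)C[C@@H]21 | intermediate
27 | C5 triflate of 26 | CC(C)(C)[Si](C)(C)O[C@@H]1C[C@](C)(O)CC[C@@H](OC(C)=O)[C@@H](CO[Si](c2ccccc2)(c2ccccc2)C(C)(C)C)[C@H](OS(=O)(=O)C(F)(F)F)[C@@H]2OC(=O)C[C@@H]21 | intermediate (not isolated)
28 | trans-bridged ether lactone (5R,6R,10R) | CC(C)(C)[Si](C)(C)O[C@@H]1C[C@@]2(C)CC[C@@H](OC(C)=O)[C@@H](CO[Si](c3ccccc3)(c3ccccc3)C(C)(C)C)[C@@H](O2)[C@@H]2OC(=O)C[C@@H]21 | intermediate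
29 | C11 dimethylaminomethyl lactone (C11 epimers) | CC(C)(C)[Si](C)(C)O[C@@H]1C[C@@]2(C)CC[C@@H](OC(C)=O)[C@@H](CO[Si](c3ccccc3)(c3ccccc3)C(C)(C)C)[C@@H](O2)[C@@H]2OC(=O)C(CN(C)C)[C@@H]21 | intermediate (not isolated)
30 | C11 trimethylammoniomethyl lactone iodide | CC(C)(C)[Si](C)(C)O[C@@H]1C[C@@]2(C)CC[C@@H](OC(C)=O)[C@@H](CO[Si](c3ccccc3)(c3ccccc3)C(C)(C)C)[C@@H](O2)[C@@H]2OC(=O)C(C[N+](C)(C)C)[C@@H]21.[I-] | intermediate (not isolated)
31 | α-methylene lactone (8-OTBS, 15-OTBDPS) | CC(C)(C)[Si](C)(C)O[C@@H]1C[C@@]2(C)CC[C@@H](OC(C)=O)[C@@H](CO[Si](c3ccccc3)(c3ccccc3)C(C)(C)C)[C@@H](O2)[C@@H]2OC(=O)C(=C)[C@@H]21 | intermediate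
32 | C8 alcohol (15-OTBDPS) | O[C@@H]1C[C@@]2(C)CC[C@@H](OC(C)=O)[C@@H](CO[Si](c3ccccc3)(c3ccccc3)C(C)(C)C)[C@@H](O2)[C@@H]2OC(=O)C(=C)[C@@H]21 | intermediate
33 | C8 methacrylate (15-OTBDPS) | C=C(C)C(=O)O[C@@H]1C[C@@]2(C)CC[C@@H](OC(C)=O)[C@@H](CO[Si](c3ccccc3)(c3ccccc3)C(C)(C)C)[C@@H](O2)[C@@H]2OC(=O)C(=C)[C@@H]21 | intermediate
34 | CNP0602302.1 (3R,4R,5R,6R,7R,8R,10R) | C=C(C)C(=O)O[C@@H]1C[C@@]2(C)CC[C@@H](OC(C)=O)[C@@H](CO)[C@@H](O2)[C@@H]2OC(=O)C(=C)[C@@H]21 | target

**Step count and risks**

Total step count: 24. Longest linear sequence: 24 steps from 1 (the route is fully linear).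

Steps most likely to fail:

1. Step 20. The transannular back-side attack requires the ring to fold into the strained inside–outside geometry. It may be outrun by loss of triflic acid towards C4 or by participation of the C3 acetate carbonyl. Fallback: place C5 in a cyclic electrophile before the lactone exists and use the alkoxide as nucleophile. Triol 25 with SO2Cl2 and Et3N would give the 5,6-cyclic sulfate F1. NaH then forms the C10 alkoxide, which opens the sulfate at C5 with inversion to the sodium sulfate monoester F2 of the trans-bridged ether. Acid hydrolysis (cat. H2SO4, THF–H2O) would give the hydroxy ester F3, which lactonises (PPTS) and rejoins the route at 28.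

2. Step 16. The bridged oxocarbenium ion may lose the proton from C4 instead of C6, or simply recapture acetate. Fallback: open the bridge and make the C5=C6 bond in the monocycle. Mild hydrolysis of 22 (PPTS, wet acetone) would give the bridged hemiketal F4, in equilibrium with the 10-hydroxy-5-ketone. KN(SiMe3)2 (2.2 equiv) and PhNTf2 should give the ring-cis C5=C6 enol triflate F5 by kinetic deprotonation of the C6 methylene. Pd(OAc)2, PPh3, HCO2H and n-Bu3N reduce it to the (Z)-cyclodecenol F6. OsO4 and NMO then add both oxygens suprafacially from the peripheral face and rejoin the route at triol 25, so steps 17 and 18 are bypassed as well.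

3. Step 10. The aldolate may revert (retro-aldol), dehydrate to the cross-conjugated 4-methylene dienone, or the alkene may slip back into conjugation. Fallback: replace the reversible aldol by an irreversible alkylation. The potassium dienolate of 13 and 2-(iodomethyl)-4,4,5,5-tetramethyl-1,3,2-dioxaborolane would give the pinacol boronate F7. Oxidation of its C–B bond with NaBO3·4H2O (THF–H2O) rejoins the route at 15.

Further compounds
F1 | step 20 | 5,6-cyclic sulfate of triol 25 | CC(C)(C)[Si](C)(C)O[C@@H]1C[C@](C)(O)CC[C@@H](OC(C)=O)[C@@H](CO[Si](c2ccccc2)(c2ccccc2)C(C)(C)C)[C@@H]2OS(=O)(=O)O[C@@H]2[C@@H]1CC(=O)OC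
F2 | step 20 | sodium C6 sulfate monoester of the trans-bridged ether (methyl ester) | CC(C)(C)[Si](C)(C)O[C@@H]1C[C@@]2(C)CC[C@@H](OC(C)=O)[C@@H](CO[Si](c3ccccc3)(c3ccccc3)C(C)(C)C)[C@@H](O2)[C@H](OS(=O)(=O)[O-])[C@@H]1CC(=O)OC.[Na+]
F3 | step 20 | trans-bridged ether with C6–OH and methyl ester | CC(C)(C)[Si](C)(C)O[C@@H]1C[C@@]2(C)CC[C@@H](OC(C)=O)[C@@H](CO[Si](c3ccccc3)(c3ccccc3)C(C)(C)C)[C@@H](O2)[C@H](O)[C@@H]1CC(=O)OC
F4 | step 16 | bridged hemiketal (closed form of the 10-hydroxy-5-ketone) | CC(C)(C)[Si](C)(C)O[C@@H]1C[C@@]2(C)CC[C@@H](OC(C)=O)[C@@H](CO[Si](c3ccccc3)(c3ccccc3)C(C)(C)C)[C@](O)(O2)C[C@@H]1CC(=O)OC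
F5 | step 16 | ring-cis C5=C6 enol triflate with free C10–OH | CC(C)(C)[Si](C)(C)O[C@@H]1C[C@](C)(O)CC[C@@H](OC(C)=O)[C@@H](CO[Si](c2ccccc2)(c2ccccc2)C(C)(C)C)/C(OS(=O)(=O)C(F)(F)F)=C\[C@@H]1CC(=O)OC
F6 | step 16 | (Z)-C5=C6 cyclodecenol with free C10–OH | CC(C)(C)[Si](C)(C)O[C@@H]1C[C@](C)(O)CC[C@@H](OC(C)=O)[C@@H](CO[Si](c2ccccc2)(c2ccccc2)C(C)(C)C)/C=C\[C@@H]1CC(=O)OC
F7 | step 10 | 4α-(pinacolborylmethyl) Δ5-3-ketone | CC(C)(C)[Si](C)(C)O[C@@H]1C[C@@]2(C)CCC(=O)[C@@H](CB3OC(C)(C)C(C)(C)O3)C2=C[C@@H]1CC(=O)OC
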